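How much product did Wednesday's flask hold at 1.0 h, and which option added most?

1. product, in percent of the substrate first charged, at 1.0 h
2. which option adds most product ("none" when 2 percentage points or less is all one gets) (grey / green / blue / ochre / none)
3. product present, with what was taken out counted in, in percent of the substrate first charged, after green
4. product present, with what was taken out counted in, in percent of the substrate first charged, after ochre

common to all: reagent 0.504 M

| run | substrate | remark | time |
|---|---|---|---|
| Wednesday's | 0.72 M | the very flask that is asked about, followed so far |  |
| Tuesday's | 1.4 M | run made earlier |  |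
| flask | 0.72 M |  | 1.0 h |

- grey: at 1.0 h add substrate, 50.0% of the amount charged, then wait 20 min
- green: at 1.0 h take out 90% of the product then present, then wait 20 min
- blue: change nothing and wait 20 min more
- ochre: at 1.0 h add reagent, 100% of the amount charged, then wait 20 min

- product taken out counts as made
- additions bring no volume worth counting

| run | time / min | product / % | substrate / % |
|---|---|---|---|
| Wednesday's | 6.00 | 23.0 | 75.6 |
| Wednesday's | 15.0 | 29.2 | 70.3 |
| Wednesday's | 20.0 | 29.7 | 70.7 |
| Wednesday's | 30.0 | 28.6 | 70.3 |
| Wednesday's | 40.0 | 29.5 | 69.3 |
| Wednesday's | 50.0 | 29.0 | 70.3 |
| Tuesday's | 0.417 | 3.7 | 95.6 |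
| Tuesday's | 1.33 | 9.3 | 90.4 |
| Tuesday's | 2.50 | 13.6 | 84.7 |
| Tuesday's | 4.00 | 17.0 | 83.2 |
| Tuesday's | 5.00 | 16.8 | 82.0 |
| Tuesday's | 6.00 | 21.3 | 80.0 |
| Tuesday's | 8.00 | 20.4 | 79.1 |

(readings scatter by 1 percentage point)

From 15.0 min on, Wednesday's product averaged 29.2%, and at the last reading product plus substrate came to 99.3%. That is 0.210 M of product, with 0.294 M of reagent free by subtraction. Tuesday's last reading, with the same reagent charge, came to 0.286 M of product, more than that, so I read Wednesday's plateau as an equilibrium and not as an exhausted charge. I carried the plateau quotient K, 1.40 L mol⁻¹, the concentration of product divided by those of free substrate and free reagent.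

The bench rule holds the reagent at its charge R and gives the share of substrate turned to product as K·R divided by one plus K·R, here 41.4%. Multiplied by the ratio of substrate to reagent charged, that share is the part of the reagent the rule consumes. The part is 59.2% in Wednesday's flask, where the reagent is the limiting reagent, and there the rule's share stands higher than the plateau. On Tuesday the part is 115%, more than the reagent charged, so the rule stops working there. Solving the balance to the end gave 21.8% for Tuesday, beside a last reading of 20.4%.

For ochre the reagent charge becomes 1.01 M. The rule gave 58.6%; putting each answer back into the free reagent gave 45.1%, 49.0% and 47.9%. Green takes out 0.189 M and ends, with that counted in, at 42.4%. Grey ends at 37.3%, and blue stays at 29.2%. So I chose ochre. Wednesday's plateau stood by 15.0 min, sooner than the 20 min allowed.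

The forecast gave 29.2%, ochre, 42.3% and 48%, holding that “the reaction stops at equilibrium, with reagent still left”.

The flask gave 29.0% at 1.0 h, and ochre added most: 19 percentage points, against 13 points for green, 8 points for grey and 0 points for blue. Green ended at 42.0% and ochre at 47.8%.

    substrate + reagent ⇌ product (K = 1.38 L mol⁻¹, k = 0.00318 L mol⁻¹ s⁻¹)

The falling back of product to substrate + reagent is the main reason Wednesday's flask stopped: the run without that step stood at 68.1% at 1.0 h, against 29.0%. After ochre, the quotient from the final amounts was 1.38 L mol⁻¹, beside 1.40 L mol⁻¹ from the plateau. For a neighbour flask, like Wednesday's but charged with 2.0 M of reagent, the rule gave 73.7%, and the rounds gave 67.3% and 68.0%. That neighbour flask held 67.6% of product at 1.0 h.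

(The readings come from a simulation with made-up constants; the scatter is artificial.)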